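| flask | solid substrate | remark | time |
|---|---|---|---|
| midnight | 0.34 M | run made earlier |  |
| autumn | 0.75 M | run made earlier |  |
| flask | 0.50 M |  | 2.5 h |

| run | time / h | isomer of the product / % | target / % |
|---|---|---|---|
| midnight | 0.250 | 18.2 | 10.6 |
| midnight | 0.417 | 43.0 | 11.9 |
| midnight | 0.667 | 66.1 | 8.6 |
| midnight | 1.00 | 84.7 | 6.3 |
| midnight | 2.00 | 95.5 | 2.8 |
| midnight | 3.00 | 96.2 | 3.2 |
| autumn | 0.200 | 4.0 | 2.7 |
| autumn | 0.667 | 36.0 | 7.8 |
| autumn | 1.00 | 58.2 | 8.1 |
| autumn | 1.50 | 85.5 | 5.7 |
| autumn | 2.50 | 95.7 | 4.4 |
| autumn | 3.00 | 95.8 | 1.7 |

(each reading ± 1 percentage point)

- share of isomer of the product in isomer of the product plus target at 5.0 min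
- share of isomer of the product in isomer of the product plus target at 25 min
- share of isomer of the product in isomer of the product plus target at 2.5 h
- which of isomer of the product and target there is more of at 2.5 h

- solid substrate is a solid; its amount is given per volume of the solution
- at the start none of the solid substrate is in solution

1. Read two constants off the autumn run. Between 0.667 h and 1.00 h, target plus isomer of the product grows by 0.507 M h⁻¹; call this the supply.

2. Divide c(target) at 1.00 h, 0.0607 M, by the supply. This gives 0.120 h, the residence time of target: what stands over what passes through.

3. Take a steady supply into target and a first-order drain. With x the time over the residence time, the isomer's share is 1 − (1 − e^(−x))/x. The supply cancels, so the charge drops out.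

4. Find where this stops. For the flask, the charge over the supply gives a clearing time of 0.987 h, which is 8.22 times the residence time and longer than 25 min.

5. Reckon the flask: 27.9% at 5.0 min and 72.1% at 25 min. At 2.5 h, past clearing, expect the late readings, such as 96.8% in the midnight run at 3.00 h, so the isomer leads.

6. The forecast, holding that “dissolution limits the early supply”, gives 35%, 75% and 97%, with isomer of the product ahead; it stands above my reckoning at both early times.

7. The flask gives 29.2%, 75.6% and 96.6%, with isomer of the product ahead.

    starting material ⇌ target (K = 5.10, k = 0.0470 min⁻¹)
    solid substrate ⇌ starting material, rate k2*(cs2 - [starting material]) while solid is left; crystals form when [starting material] > cs2 (solubility = 0.250 M, k = 0.170 min⁻¹)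
    target ⇌ isomer of the product (K = 29.0, k = 0.210 min⁻¹)

With 0.120 h, the flask's early shares lie 1.3 percentage points and 3.5 points above the reckoning. Now take the neighbour charged with 0.12 M, less than the solubility of 0.25 M. The supply from the autumn run does not carry over to this neighbour: even its whole charge as starting material would pass 0.338 M h⁻¹ into target, less than that supply. Apply the residence-time rule to the neighbour anyway, and it gives 27.9% at 5.0 min and 72.1% at 25 min. The neighbour gives 30.2% at 5.0 min and 83.5% at 25 min, above the rule at the later time. At 2.5 h the neighbour's share is 96.6%, with target at 3.34% of its charge.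

Readings and results were generated by integration for substances that don't exist.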